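**Strategy**

Ring atoms are labelled C1 (carbon carrying two prenyl groups), C2 (C=O), C3 (carbon carrying the isobutyryl group), C4 (enol carbon), C5 (tertiary carbinol, the only stereocentre) and C6 (C=O). The C3=C4 enol unit is a masked alkyne: lifting it out and reconnecting C2 to C5 leaves a mirror-symmetric cyclobutane-1,3-dione (C1, C2, C5, C6) with enantiotopic carbonyls. A nickel-catalysed, ligand-controlled insertion of an acyl ynol ether into one C5–carbonyl bond therefore forms C2–C3 and C4–C5, the six-membered ring and the C5 configuration in a single operation. The precursor is the achiral 2,2,4-triprenyl-4-(triethylsilyloxy)cyclobutane-1,3-dione, reached by ketene–ynol ether cycloaddition, hydrolysis, enolate hydroxylation and silylation.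

Key step: step 9

Assumption: prenyl means 3-methylbut-2-enyl. The target SMILES corresponds to (S) at C5 (position 6 in the systematic names). The sense of induction of the chiral ligand in step 9 cannot be predicted, so the ligand antipode that delivers (S) is to be used.

**Route**

Step 1
Reactants: 1 dimethyl malonate; 2 prenyl bromide (1-bromo-3-methylbut-2-ene)
Product: 4 dimethyl 2,2-bis(3-methylbut-2-enyl)malonate, via monoprenyl malonate 3 (not isolated)
Conditions: NaH (2.3 equiv), 2 (2.3 equiv), THF/DMF, 0 °C → rt
Reagents that add atoms: none
Why: Twofold malonic ester alkylation, in which the sodium enolate attacks the primary allylic bromide by SN2 and the monoalkylated ester is deprotonated and alkylated again in the same flask.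

Step 2
Reactants: 4 dimethyl 2,2-bis(3-methylbut-2-enyl)malonate
Product: 6 5-methyl-2-(3-methylbut-2-enyl)hex-4-enoic acid, via methyl ester 5 (not isolated)
Conditions: LiCl, H2O, DMSO, 160 °C; then LiOH, H2O/MeOH, 50 °C; then 1 M HCl, 0 °C
Reagents that add atoms: lithium hydroxide, [Li+].[OH-]
Why: Krapcho dealkoxycarbonylation removes one ester under neutral conditions that spare the prenyl groups, and saponification in the same flask with cold acidification gives the acid without the hot acid that would lactonise it.

Step 3
Reactants: 7 ethoxyacetylene (ethoxyethyne); 2 prenyl bromide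
Product: 9 1-ethoxy-5-methylhex-4-en-1-yne, via lithium ethoxyacetylide 8 (not isolated)
Conditions: n-BuLi, THF, −78 °C; then 2, DMPU, −78 °C → rt
Reagents that add atoms: none
Why: Deprotonation of the terminal ynol ether and SN2 alkylation of the lithium acetylide at the primary carbon of the allylic bromide in a dipolar cosolvent is the standard entry to 1-alkoxy-1-alkynes.

Step 4
Reactants: 6 5-methyl-2-(3-methylbut-2-enyl)hex-4-enoic acid; 9 1-ethoxy-5-methylhex-4-en-1-yne
Product: 12 3-ethoxy-2,4,4-tris(3-methylbut-2-enyl)cyclobut-2-en-1-one, via acid chloride 10 (not isolated), via diprenylketene 11 (not isolated)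
Conditions: 1-chloro-N,N,2-trimethylprop-1-en-1-amine, toluene, 0 °C → rt; then 9 (1.5 equiv), Et3N, 60 °C
Reagents that add atoms: none
Why: The α-chloroenamine makes the acid chloride without releasing HCl, triethylamine dehydrochlorinates it to the dialkylketene, and a ketene–ynol ether [2+2] cycloaddition joins the ketene carbonyl carbon to the nucleophilic prenyl-bearing alkyne carbon, which fixes the 3-ethoxycyclobutenone regiochemistry without creating a stereocentre.

Step 5
Reactants: 12 3-ethoxy-2,4,4-tris(3-methylbut-2-enyl)cyclobut-2-en-1-one
Product: 13 3-hydroxy-2,4,4-tris(3-methylbut-2-enyl)cyclobut-2-en-1-one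
Conditions: 1 M aq. HCl, THF, rt
Reagents that add atoms: water, O
Why: Acid hydrolysis of the vinylogous ester (addition of water, loss of ethanol) is the usual passage from a 3-alkoxycyclobutenone to the cyclobutane-1,3-dione, which rests as its acidic enol, and dilute acid at room temperature should leave the prenyl groups alone.

Step 6
Reactants: 13 3-hydroxy-2,4,4-tris(3-methylbut-2-enyl)cyclobut-2-en-1-one
Product: 15 2-hydroxy-2,4,4-tris(3-methylbut-2-enyl)cyclobutane-1,3-dione, via potassium enolate 14 (not isolated)
Conditions: KN(SiMe3)2 (1.05 equiv), THF, −78 °C; 3-phenyl-2-(phenylsulfonyl)oxaziridine, −78 → −40 °C; AcOH, −78 °C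
Reagents that add atoms: 3-phenyl-2-(phenylsulfonyl)oxaziridine, O=S(=O)(N1OC1c1ccccc1)c1ccccc1
Why: Enolate hydroxylation with an N-sulfonyloxaziridine transfers electrophilic oxygen to the carbon between the two carbonyls and does not epoxidise the trisubstituted alkenes; the new carbinol carbon lies on the mirror plane, so no stereocentre arises, and the cold acetic acid quench keeps the now non-enolisable dione away from base.

Step 7
Reactants: 15 2-hydroxy-2,4,4-tris(3-methylbut-2-enyl)cyclobutane-1,3-dione
Product: 16 2,2,4-tris(3-methylbut-2-enyl)-4-(triethylsilyloxy)cyclobutane-1,3-dione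
Conditions: Et3SiOTf, 2,6-lutidine, CH2Cl2, −78 → 0 °C
Reagents that add atoms: triethylsilyl trifluoromethanesulfonate, CC[Si](CC)(CC)OS(=O)(=O)C(F)(F)F
Why: Silylation of a hindered tertiary alcohol with a silyl triflate and a non-nucleophilic pyridine base is standard and avoids nucleophiles that could open the strained dione; the triethylsilyl ether should survive chromatography and the neutral nickel step yet fall to dilute acid, and the product keeps its mirror plane.

Step 8
Reactants: 7 ethoxyacetylene; 17 isobutyryl chloride (2-methylpropanoyl chloride)
Product: 20 1-ethoxy-4-methylpent-1-yn-3-one, via ethoxyethynylmagnesium bromide 18 (not isolated), via ethoxyethynylzinc chloride 19 (not isolated)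
Conditions: EtMgBr, THF, 0 °C → rt; ZnCl2, 0 °C; 17, Pd(PPh3)4 (3 mol%), 0 °C → rt
Reagents that add atoms: none
Why: Ethylmagnesium bromide deprotonates the terminal ynol ether to the alkynyl Grignard reagent, transmetalation gives the alkynylzinc chloride, and its palladium-catalysed acylation with the acid chloride (Negishi acylation) gives the ynone without the double addition seen with more basic acetylides and without a nucleophilic amine by-product that could add to the push–pull alkyne.

Step 9
Reactants: 16 2,2,4-tris(3-methylbut-2-enyl)-4-(triethylsilyloxy)cyclobutane-1,3-dione; 20 1-ethoxy-4-methylpent-1-yn-3-one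
Product: 21 (6S)-5-ethoxy-4-(2-methylpropanoyl)-2,2,6-tris(3-methylbut-2-enyl)-6-(triethylsilyloxy)cyclohex-4-ene-1,3-dione
Conditions: Ni(cod)2 (10 mol%), BINOL-derived N,N-bis(1-phenylethyl)phosphoramidite (12 mol%; all-like diastereomer, as the enantiomer that delivers (6S)-21), toluene, 40 °C, 20 (2 equiv) added over 8 h
Reagents that add atoms: none
Why: Proposed new method: zerovalent nickel carrying one chiral phosphoramidite should couple the alkyne with one strained ring carbonyl by oxidative cyclisation (C3 to C2, nickel on the carbonyl oxygen and on C4), β-carbon elimination of the nickel alkoxide should then cut C2–C5 with release of ring strain, and reductive elimination should join C4 to C5; direct insertion of nickel into C2–C5 followed by addition of the nickel enolate to the ynone would lead to the same product. The closest known reaction type is the nickel-catalysed insertion of alkynes into cyclobutanones to give cyclohex-2-enones, with rhodium- and nickel-catalysed desymmetrising ring expansions of prochiral cyclobutanones as the stereochemical precedent, whereas a 1,3-dione with two quaternary α-carbons and an acyl ynol ether as partner are untested. The six-membered ring closes by two-carbon ring expansion of the four-membered ring, that is by C–C reductive elimination from a seven-membered nickelacycle in which C5 is the carbon of a nickel enolate of the C6 ketone. C5 becomes a stereocentre because only one of its two enantiotopic acyl bonds is exchanged, and the chiral ligand controls it, either by choosing the pro-R carbonyl for the first C–C bond (nickel then replaces and returns carbon at C5 with retention) or, should the nickel enolate pass through its oxygen-bound form, by choosing the enolate face in the C4–C5 bond formation. Besides this, cleavage must occur toward C5 and not C1, which the substrate favours because the oxygen-substituted C5 gives the more acidic, α-oxygenated enolate and is no more crowded at the ring than C1 with its two CH2 groups, and the alkyne must be oriented with C3 toward C2, which the push–pull polarisation favours by pairing the nucleophilic acyl-bearing C3 with the acyl carbon C2 and the electrophilic ethoxy-bearing C4 with the enolate carbon C5. The weakly nucleophilic phosphoramidite is chosen so that the ligand does not add to the Michael-acceptor ynone, slow addition limits alkyne oligomerisation, and 40 °C stays below the temperature at which ethyl ynol ethers fragment.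

Step 10
Reactants: 21 (6S)-5-ethoxy-4-(2-methylpropanoyl)-2,2,6-tris(3-methylbut-2-enyl)-6-(triethylsilyloxy)cyclohex-4-ene-1,3-dione
Product: 23 (6S)-5,6-dihydroxy-4-(2-methylpropanoyl)-2,2,6-tris(3-methylbut-2-enyl)cyclohex-4-ene-1,3-dione, via silyl-protected triketone 22 (not isolated)
Conditions: 1 M aq. HCl, THF, 0 °C → rt
Reagents that add atoms: water, O
Why: The doubly activated vinylogous ester at C4 should hydrolyse first by addition–elimination of water and the tertiary triethylsilyl ether should then fall to the same dilute acid (acid-catalysed desilylation); C5 is quaternary and non-enolisable, so its configuration is untouched, and room temperature should avoid acid cyclisation of the prenyl groups and α-ketol rearrangement.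

**Compound list**

1 | dimethyl malonate | COC(=O)CC(=O)OC | starting material
2 | prenyl bromide (1-bromo-3-methylbut-2-ene) | CC(C)=CCBr | starting material
3 | dimethyl 2-(3-methylbut-2-enyl)malonate | COC(=O)C(CC=C(C)C)C(=O)OC | intermediate
4 | dimethyl 2,2-bis(3-methylbut-2-enyl)malonate | COC(=O)C(CC=C(C)C)(CC=C(C)C)C(=O)OC | intermediate
5 | methyl 5-methyl-2-(3-methylbut-2-enyl)hex-4-enoate | COC(=O)C(CC=C(C)C)CC=C(C)C | intermediate
6 | 5-methyl-2-(3-methylbut-2-enyl)hex-4-enoic acid | CC(C)=CCC(CC=C(C)C)C(=O)O | intermediate
7 | ethoxyacetylene (ethoxyethyne) | CCOC#C | starting material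
8 | lithium ethoxyacetylide | [Li]C#COCC | intermediate
9 | 1-ethoxy-5-methylhex-4-en-1-yne | CCOC#CCC=C(C)C | intermediate
10 | 5-methyl-2-(3-methylbut-2-enyl)hex-4-enoyl chloride | CC(C)=CCC(CC=C(C)C)C(Cl)=O | intermediate
11 | 5-methyl-2-(3-methylbut-2-enyl)hexa-1,4-dien-1-one (diprenylketene) | CC(C)=CCC(CC=C(C)C)=C=O | intermediate
12 | 3-ethoxy-2,4,4-tris(3-methylbut-2-enyl)cyclobut-2-en-1-one | CCOC1=C(CC=C(C)C)C(=O)C1(CC=C(C)C)CC=C(C)C | intermediate
13 | 3-hydroxy-2,4,4-tris(3-methylbut-2-enyl)cyclobut-2-en-1-one (enol of the 1,3-dione) | OC1=C(CC=C(C)C)C(=O)C1(CC=C(C)C)CC=C(C)C | intermediate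
14 | potassium 3-oxo-2,4,4-tris(3-methylbut-2-enyl)cyclobut-1-en-1-olate | [K+].[O-]C1=C(CC=C(C)C)C(=O)C1(CC=C(C)C)CC=C(C)C | intermediate
15 | 2-hydroxy-2,4,4-tris(3-methylbut-2-enyl)cyclobutane-1,3-dione (achiral) | CC(C)=CCC1(O)C(=O)C(CC=C(C)C)(CC=C(C)C)C1=O | intermediate
16 | 2,2,4-tris(3-methylbut-2-enyl)-4-(triethylsilyloxy)cyclobutane-1,3-dione (achiral) | CC[Si](CC)(CC)OC1(CC=C(C)C)C(=O)C(CC=C(C)C)(CC=C(C)C)C1=O | intermediate
17 | isobutyryl chloride (2-methylpropanoyl chloride) | CC(C)C(Cl)=O | starting material
18 | ethoxyethynylmagnesium bromide | CCOC#C[Mg]Br | intermediate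
19 | ethoxyethynylzinc chloride | CCOC#C[Zn]Cl | intermediate
20 | 1-ethoxy-4-methylpent-1-yn-3-one | CCOC#CC(=O)C(C)C | intermediate
21 | (6S)-5-ethoxy-4-(2-methylpropanoyl)-2,2,6-tris(3-methylbut-2-enyl)-6-(triethylsilyloxy)cyclohex-4-ene-1,3-dione | CC(C)=CCC1(CC=C(C)C)C(=O)C(C(=O)C(C)C)=C(OCC)[C@@](O[Si](CC)(CC)CC)(CC=C(C)C)C1=O | intermediate
22 | (6S)-5-hydroxy-4-(2-methylpropanoyl)-2,2,6-tris(3-methylbut-2-enyl)-6-(triethylsilyloxy)cyclohex-4-ene-1,3-dione | CC(C)=CCC1(CC=C(C)C)C(=O)C(C(=O)C(C)C)=C(O)[C@@](O[Si](CC)(CC)CC)(CC=C(C)C)C1=O | intermediate
23 | (6S)-5,6-dihydroxy-4-(2-methylpropanoyl)-2,2,6-tris(3-methylbut-2-enyl)cyclohex-4-ene-1,3-dione | CC(C)=CCC1(CC=C(C)C)C(=O)C(C(=O)C(C)C)=C(O)[C@@](O)(CC=C(C)C)C1=O | target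

**Count**

Total steps: 10. Longest linear sequence: 8 steps (steps 1, 2, 4, 5, 6, 7, 9, 10); steps 3 and 8 are side branches.

**Steps most likely to fail**

1. Step 9. Several processes could defeat it: oligomerisation of the ynone at nickel faster than its coupling with the dione; ring cleavage on the C1 side; reversed alkyne orientation, since a conjugated acyl group tends to draw nickel to C3; weak discrimination between the enantiotopic carbonyls; or silyl transfer within the nickel enolate. The fallback uses known reactions only, sets out from 17 and 2 and comes back at 23. Friedel–Crafts acylation of commercial benzene-1,3,5-triol with 17 (AlCl3, nitrobenzene) should give 2-methyl-1-(2,4,6-trihydroxyphenyl)propan-1-one F1. Threefold C-prenylation of F1 with 2 (NaOMe, MeOH, 0 °C) should give colupulone F2. The sodium enolate of F2 would then be hydroxylated at the prenyl-bearing ring carbon C5 with an enantiopure (camphorsulfonyl)oxaziridine (reagent-controlled asymmetric enolate hydroxylation), the reagent antipode being chosen for the (S) carbinol. Enantiomeric purity would be raised, if needed, on a chiral stationary phase to give 23.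

2. Step 6. The highly stabilised enolate may take up oxygen only sluggishly, and the alkoxide formed first may trigger ring cleavage or acyloin-type rearrangement of the non-enolisable dione before the quench. The fallback sets out from 13 and comes back at 15 without a basic stage. One-electron oxidation of 13 with (NH4)2Ce(NO3)6 in MeCN in the presence of TEMPO should trap the dione radical as 2-[(2,2,6,6-tetramethylpiperidin-1-yl)oxy]-2,4,4-tris(3-methylbut-2-enyl)cyclobutane-1,3-dione F3. Zinc dust in AcOH/THF/H2O would then cleave the N–O bond of F3 to give 15.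

3. Step 8. Conjugate addition of nucleophiles to the push–pull ynone, or its hydration and oligomerisation during formation and isolation, may erode the material. The fallback sets out from 7 and comes back at 20 through a change of oxidation level. The magnesium acetylide 18, made from 7 with EtMgBr as in the first operation of step 8, is added to commercial 2-methylpropanal (THF, −40 → 0 °C) to give racemic 1-ethoxy-4-methylpent-1-yn-3-ol F4. The propargylic alcohol F4 is then oxidised with MnO2 in CH2Cl2 at rt, without aqueous work-up, to 20.

**Further compounds**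

F1 | step 9 | 2-methyl-1-(2,4,6-trihydroxyphenyl)propan-1-one | CC(C)C(=O)c1c(O)cc(O)cc1O
F2 | step 9 | colupulone, 3,5-dihydroxy-2-(2-methylpropanoyl)-4,6,6-tris(3-methylbut-2-enyl)cyclohexa-2,4-dien-1-one | CC(C)=CCC1=C(O)C(CC=C(C)C)(CC=C(C)C)C(=O)C(C(=O)C(C)C)=C1O
F3 | step 6 | 2-[(2,2,6,6-tetramethylpiperidin-1-yl)oxy]-2,4,4-tris(3-methylbut-2-enyl)cyclobutane-1,3-dione | CC(C)=CCC1(ON2C(C)(C)CCCC2(C)C)C(=O)C(CC=C(C)C)(CC=C(C)C)C1=O
F4 | step 8 | 1-ethoxy-4-methylpent-1-yn-3-ol (racemic) | CCOC#CC(O)C(C)C
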